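Atom numbering used below for the lactone ring: O1, C2 (C=O), C3 (carries the arylidene), C4 (stereocentre), C5 (OCH2).

**Plan**

- **Retrosynthesis.** First the phenol is masked as its acetate and one H at C5 is replaced by a p-tolylthio helper. Next the exocyclic C3=CH bond is cut to vanillin acetate and a CCl2 group at C3. Then O1-C5 and C3-C4 are cut together, leaving dichloroketene (C3=C2=O) and an (E)-1-alkenyl p-tolyl sulfoxide (S-C5=C4-CH2Ar). Last, C4=C5 is cut to (3,4-dimethoxyphenyl)acetaldehyde and methyl p-tolyl sulfoxide.
- **Enabling feature.** In the butyrolactone ring the C5H2-C4H pair carries O1 on its unbranched carbon and the acyl carbon C3 on its branched carbon. C5 bears only hydrogen and C3 is sp2. This is the imprint of a ketene added across an alkenyl sulfoxide, with sulfur parked on C5 and two chlorines on C3.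
- **Forward order.** The chain is joined by olefination, the lactone (the only ring made) arises in one operation, the arylidene is built from the CCl2 group, and then sulfur and acetyl are removed.
- **Stereochemistry.** C4 comes from the sulfur stereocentre of commercial (S)-methyl p-tolyl sulfoxide by suprafacial [3,3] transfer. The E arylidene geometry comes from the reductive elimination in step 3 and is also the thermodynamic one.

Key step: step 2

Assumption: the sense of sulfur-to-carbon transfer follows the usual rotamer model for this lactonisation (S-O bond perpendicular to the alkene plane, lone pair syn to C=C, tolyl outside); if the opposite sense were found, (R)-methyl p-tolyl sulfoxide would be used with no other change.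

**Step 1**
Reactants: 1 (S)-methyl p-tolyl sulfoxide; 2 diethyl chlorophosphate; 3 2-(3,4-dimethoxyphenyl)acetaldehyde
Product: 5 4-{(E)-3-[(S)-p-tolylsulfinyl]prop-2-en-1-yl}-1,2-dimethoxybenzene, via sulfinylmethylphosphonate 4 (not isolated)
Conditions: LiN(iPr)2 (2.1 equiv), THF, -78 °C; 2, -78 °C; then 3, -78 to 0 °C; aq NH4Cl; chromatography to remove the Z isomer
Reagents that add atoms: none
Why: C-phosphorylation of the lithiated sulfoxide followed by Horner-Wadsworth-Emmons olefination in the same flask should give mainly the E-alkenyl sulfoxide without touching the sulfur stereocentre, and the bases left at the end (lithium diethyl phosphate, diisopropylamine) are too weak to move the double bond into conjugation with the arene.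

**Step 2**
Reactants: 5 4-{(E)-3-[(S)-p-tolylsulfinyl]prop-2-en-1-yl}-1,2-dimethoxybenzene; 6 trichloroacetyl chloride
Product: 10 (4S,5S)-3,3-dichloro-4-(3,4-dimethoxybenzyl)-5-(p-tolylthio)dihydrofuran-2(3H)-one, via dichloroketene 7 (not isolated), via acyloxysulfonium enolate 8 (not isolated), via thionium carboxylate 9 (not isolated)
Conditions: Zn-Cu couple (excess), THF, -45 to 0 °C, 6 (3 equiv) added slowly
Reagents that add atoms: none
Why: Zinc dechlorinates 6 to dichloroketene 7, whose carbonyl carbon is attacked by the sulfinyl oxygen of 5 to give the acyloxysulfonium enolate 8; a charge-accelerated [3,3]-sigmatropic shift over CCl2=C-O-S-C5=C4 then makes C3-C4 and breaks S-O, and the carboxylate of the resulting thionium ion 9 closes on C5 to make O1-C5. The closest known reaction type is the lactonisation of 1-alkenyl sulfoxides with dichloroketene (Marino lactonisation, an additive Pummerer process), established for 2-alkyl-substituted E- and Z-alkenyl p-tolyl sulfoxides. The lactone ring closes in the 5-exo-trig mode, oxygen attacking the carbon of C5=S+ while sulfur stays outside the ring. C4 is controlled by the sulfur stereocentre: in the reacting rotamer the S-O bond stands perpendicular to the alkene plane with the lone pair syn to C=C and the tolyl group outside, so CCl2 is handed to the face of C4 on which oxygen lies, and the S sulfoxide on the E alkene should give the arrangement that is R in the target (called 4S in 10 only because CCl2 outranks C5). C5 should be set trans to the benzyl group because carbon and oxygen arrive on the same face of the E alkene, and this centre is erased in step 4. The step needs O-acylation and rearrangement to outrun [2+2] cycloaddition, loss of a benzylic proton (vinylogous Pummerer path), reduction of the sulfoxide by zinc and acylation of the dimethoxyphenyl ring, which the electron-poor alkene, the very electrophilic ketene kept at low concentration and the low temperature should secure.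

**Step 3**
Reactants: 10 (4S,5S)-3,3-dichloro-4-(3,4-dimethoxybenzyl)-5-(p-tolylthio)dihydrofuran-2(3H)-one; 11 vanillin acetate (4-formyl-2-methoxyphenyl acetate)
Product: 13 4-{(E)-[(4R,5S)-4-(3,4-dimethoxybenzyl)-2-oxo-5-(p-tolylthio)dihydrofuran-3(2H)-ylidene]methyl}-2-methoxyphenyl acetate, via chloro aldolate 12 (not isolated)
Conditions: CrCl2 (6 equiv), THF, 25 to 60 °C
Reagents that add atoms: none
Why: Divalent chromium reduces one C-Cl bond to a trivalent chromium enolate that adds to the aldehyde (Reformatsky-type aldol), then reduces the second C-Cl bond and expels the oxido-chromium group, a sequence known for open-chain 2,2-dichloroalkanoates to give E-2-substituted enoates under neutral conditions, so C4 is untouched and both chlorine helpers leave while the arylidene is made.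

**Step 4**
Reactants: 13 4-{(E)-[(4R,5S)-4-(3,4-dimethoxybenzyl)-2-oxo-5-(p-tolylthio)dihydrofuran-3(2H)-ylidene]methyl}-2-methoxyphenyl acetate
Product: 14 4-{(E)-[(R)-4-(3,4-dimethoxybenzyl)-2-oxodihydrofuran-3(2H)-ylidene]methyl}-2-methoxyphenyl acetate
Conditions: Bu3SnH (1.5 equiv, slow addition), AIBN (cat.), toluene, 90 °C
Reagents that add atoms: none
Why: In this radical desulfurisation the stannyl radical attacks sulfur and releases the oxygen-stabilised C5 radical, which has no favourable cyclisation open to it and takes hydrogen from Bu3SnH, a reduction known for 5-arylthio lactones that keeps the O1-C5 bond, C4 and the trisubstituted enoate.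

**Step 5**
Reactants: 14 4-{(E)-[(R)-4-(3,4-dimethoxybenzyl)-2-oxodihydrofuran-3(2H)-ylidene]methyl}-2-methoxyphenyl acetate
Product: 15 (3E,4R)-4-(3,4-dimethoxybenzyl)-3-(4-hydroxy-3-methoxybenzylidene)dihydrofuran-2(3H)-one (CNP0146216.1)
Conditions: NH4OAc, MeOH/H2O (4:1), 25 °C
Reagents that add atoms: none
Why: Neutral solvolysis of the aryl acetate, which is far more electrophilic than the conjugated lactone, should free the phenol without a base strong enough to move the double bond into the ring or to epimerise C4.

**Compound list**

1 | (S)-methyl p-tolyl sulfoxide | C[S@](=O)c1ccc(C)cc1 | starting material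
2 | diethyl chlorophosphate | CCOP(=O)(Cl)OCC | starting material
3 | 2-(3,4-dimethoxyphenyl)acetaldehyde | COc1ccc(CC=O)cc1OC | starting material
4 | diethyl {[(R)-p-tolylsulfinyl]methyl}phosphonate (present as its lithium salt; same spatial arrangement at sulfur as 1) | CCOP(=O)(OCC)C[S@](=O)c1ccc(C)cc1 | intermediate
5 | 4-{(E)-3-[(S)-p-tolylsulfinyl]prop-2-en-1-yl}-1,2-dimethoxybenzene | COc1ccc(C/C=C/[S@](=O)c2ccc(C)cc2)cc1OC | intermediate
6 | trichloroacetyl chloride | ClC(Cl)(Cl)C(Cl)=O | starting material
7 | dichloroketene | ClC(Cl)=C=O | intermediate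
8 | acyloxysulfonium enolate (zwitterion from O-acylation of 5 by 7) | COc1ccc(C/C=C/[S@+](OC([O-])=C(Cl)Cl)c2ccc(C)cc2)cc1OC | intermediate
9 | thionium carboxylate (zwitterion after the [3,3] shift) | [O-]C(=O)C(Cl)(Cl)[C@@H](Cc1ccc(OC)c(OC)c1)C=[S+]c1ccc(C)cc1 | intermediate
10 | (4S,5S)-3,3-dichloro-4-(3,4-dimethoxybenzyl)-5-(p-tolylthio)dihydrofuran-2(3H)-one | O=C1O[C@@H](Sc2ccc(C)cc2)[C@H](Cc2ccc(OC)c(OC)c2)C1(Cl)Cl | intermediate
11 | vanillin acetate (4-formyl-2-methoxyphenyl acetate) | CC(=O)Oc1ccc(C=O)cc1OC | starting material
12 | chloro aldolate (chromium alkoxide, drawn as the free alcohol; C3 and carbinol centres undefined) | CC(=O)Oc1ccc(C(O)C2(Cl)C(=O)O[C@@H](Sc3ccc(C)cc3)[C@@H]2Cc2ccc(OC)c(OC)c2)cc1OC | intermediate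
13 | 4-{(E)-[(4R,5S)-4-(3,4-dimethoxybenzyl)-2-oxo-5-(p-tolylthio)dihydrofuran-3(2H)-ylidene]methyl}-2-methoxyphenyl acetate | CC(=O)Oc1ccc(/C=C2/C(=O)O[C@@H](Sc3ccc(C)cc3)[C@@H]2Cc2ccc(OC)c(OC)c2)cc1OC | intermediate
14 | 4-{(E)-[(R)-4-(3,4-dimethoxybenzyl)-2-oxodihydrofuran-3(2H)-ylidene]methyl}-2-methoxyphenyl acetate | CC(=O)Oc1ccc(/C=C2/C(=O)OC[C@@H]2Cc2ccc(OC)c(OC)c2)cc1OC | intermediate
15 | (3E,4R)-4-(3,4-dimethoxybenzyl)-3-(4-hydroxy-3-methoxybenzylidene)dihydrofuran-2(3H)-one | COc1cc(/C=C2/C(=O)OC[C@@H]2Cc2ccc(OC)c(OC)c2)ccc1O | target

Total step count: 5. Longest linear sequence: 5 steps (1 to 5 to 10 to 13 to 14 to 15).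

**Steps most likely to fail**

**Step 3.**
- What may go wrong: protonation of the chromium enolate (plain dechlorination), fragmentation of the enolate with opening of the thio-substituted lactone, loss of p-thiocresol across C4-C5 once the arylidene is in place, or poor control of the alkene geometry.
- Fallback: it sets out from 10 and comes back at 15, removing all helpers before the arylidene is built.
- Excess Bu3SnH with AIBN in hot toluene strips both chlorines and the thio group to give (R)-4-(3,4-dimethoxybenzyl)dihydrofuran-2(3H)-one F1.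
- The lithium enolate of F1 (LiN(SiMe3)2, THF, -78 °C) is added to commercial 4-(tert-butyldimethylsilyloxy)-3-methoxybenzaldehyde, anti to the benzyl group, to give the trans aldol (3S,4R)-3-{[4-(tert-butyldimethylsilyloxy)-3-methoxyphenyl](hydroxy)methyl}-4-(3,4-dimethoxybenzyl)dihydrofuran-2(3H)-one F2.
- Mesylation (MsCl, Et3N) and elimination with DBU give the E-arylidene silyl ether (3E,4R)-3-[4-(tert-butyldimethylsilyloxy)-3-methoxybenzylidene]-4-(3,4-dimethoxybenzyl)dihydrofuran-2(3H)-one F3.
- Bu4NF buffered with AcOH then gives 15.

**Step 2.**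
- What may go wrong: loss of a benzylic proton from 8 instead of rearrangement, deoxygenation of the sulfoxide by zinc, or leakage through the minor rotamer with erosion of the chirality transfer.
- Fallback: it sets out from 6 and comes back at 15, taking the stereocentre from a desymmetrisation instead.
- Dichloroketene 7 made from 6 is added in a [2+2] cycloaddition to commercial methyl eugenol to give racemic 2,2-dichloro-3-(3,4-dimethoxybenzyl)cyclobutan-1-one F4.
- Zn in AcOH gives the prochiral 3-(3,4-dimethoxybenzyl)cyclobutan-1-one F5.
- An enantioselective Baeyer-Villiger oxidation with a Baeyer-Villiger monooxygenase of the required sense (O2, cofactor recycling) gives F1, which is carried through F2 and F3 to 15 as described above.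

**Step 1.**
- What may go wrong: enolisation of the arylacetaldehyde, poor E/Z selectivity (the Z isomer would deliver the wrong enantiomer at C4), or a base-induced shift of the double bond to the allylic sulfoxide, which racemises by [2,3]-sigmatropic rearrangement.
- Fallback: it sets out from 3 and comes back at 5, joining sulfur to a preformed E-alkenyl metal.
- Takai olefination of 3 (CHI3, CrCl2, THF/dioxane) gives (E)-4-(3-iodoallyl)-1,2-dimethoxybenzene F6.
- Iodine-lithium exchange (tBuLi, Et2O, -78 °C) and transmetalation with MgBr2·OEt2 follow.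
- Andersen substitution on commercial (1S,2R,5S)-menthyl (R)-p-toluenesulfinate (inverse addition, -78 °C) gives 5 with inversion at sulfur and retention of the alkene geometry.

**Further compounds**

F1 | step 3 | (R)-4-(3,4-dimethoxybenzyl)dihydrofuran-2(3H)-one | O=C1OC[C@H](Cc2ccc(OC)c(OC)c2)C1
F2 | step 3 | (3S,4R)-3-{[4-(tert-butyldimethylsilyloxy)-3-methoxyphenyl](hydroxy)methyl}-4-(3,4-dimethoxybenzyl)dihydrofuran-2(3H)-one (carbinol centre undefined) | COc1cc(C(O)[C@H]2C(=O)OC[C@@H]2Cc2ccc(OC)c(OC)c2)ccc1O[Si](C)(C)C(C)(C)C
F3 | step 3 | (3E,4R)-3-[4-(tert-butyldimethylsilyloxy)-3-methoxybenzylidene]-4-(3,4-dimethoxybenzyl)dihydrofuran-2(3H)-one | COc1cc(/C=C2/C(=O)OC[C@@H]2Cc2ccc(OC)c(OC)c2)ccc1O[Si](C)(C)C(C)(C)C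
F4 | step 2 | 2,2-dichloro-3-(3,4-dimethoxybenzyl)cyclobutan-1-one (racemic) | O=C1CC(Cc2ccc(OC)c(OC)c2)C1(Cl)Cl
F5 | step 2 | 3-(3,4-dimethoxybenzyl)cyclobutan-1-one | O=C1CC(Cc2ccc(OC)c(OC)c2)C1
F6 | step 1 | (E)-4-(3-iodoallyl)-1,2-dimethoxybenzene | COc1ccc(C/C=C/I)cc1OC
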